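The runs were generated by integration with constants of no real substance; the scatter is artificial.

14.0% was where Wednesday's run ended: target began at 0.0150 /min of the charge and then flattened, as a source does against a first-order sink.

the same everywhere: substrate 0.51 M

|  | reagent | free catalyst | temperature | remark | time |
|---|---|---|---|---|---|
| Friday's | 1.8 equiv | 3.5 mol% | 10 °C | run made earlier |  |
| Wednesday's | 1.8 equiv | 5.5 mol% | 38 °C | run made earlier |  |
| midnight | 1.80 equiv | 2.5 mol% | 45 °C |  | 30 min |
| winter | 1.80 equiv | 2.5 mol% | 60 °C |  | 30 min |
| summer | 1.80 equiv | 2.5 mol% | 30 °C |  | 30 min |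
| dawn | 1.80 equiv | 2.5 mol% | 15 °C |  | 30 min |

- Friday's (time / min: target / %): 25.0: 4.0; 50.0: 6.3; 60.0: 6.6; 80.0: 8.8; 120: 12.3; 150: 15.3; 180: 16.2
- Wednesday's (time / min: target / %): 1.50: 2.1; 5.00: 7.5; 8.00: 9.7; 12.0: 12.6; 20.0: 13.3; 25.0: 14.0; 30.0: 14.0

(standard deviation of a reading: 0.5 percentage points)

- the flask that comes out highest in amount of target, in percent of the substrate charged, or "all alike" when all lie within 1.5 percentage points (midnight / winter / summer / dawn / all alike)
- target at the end, in percent of the substrate charged, midnight
- target at the end, in percent of the substrate charged, winter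
- target at the end, in percent of the substrate charged, summer
- target at the end, in percent of the substrate charged, dawn



I supposed that target is made at a rate proportional to c(substrate)·c(reagent) and lost at a rate proportional to c(free catalyst)·c(target). Scaled inversely with loading from Wednesday's last reading, taken as if the charges there were still whole, this gave 30.8% at 2.5 mol%: the ceiling, my estimate of the level of target at which making and loss balance while the charges are whole. At Friday's loading the ceiling came to 22.0%. With Friday's slope of 0.00160 /min, an exponential rise toward it gives 16.1% at 180 min, against a reading of 16.2%. So I let the ceiling stand at every temperature of my reckoning, while the two slopes, whose runs differ in loading as well but which my making term takes without the catalyst, gave a reading of the activation energy of 58.6 kJ/mol.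

Slopes for dawn, summer, midnight and winter came to 0.00246 /min, 0.00825 /min, 0.0247 /min and 0.0669 /min. Substrate is the limiting reagent, so I reckoned the fraction of it left, second-order with the reagent excess, keeping the same order of flasks. At mid-run that fraction was 96.4%, 88.7%, 71.3% and 44.2%. In my reckoning the ceiling shrank with the fractions left of substrate and reagent, and the rise toward it gave the rest. My target figures were 6.21%, 14.1%, 16.8% and 9.37%, so midnight led. Midnight's books, as I reckoned them, closed with 53.3% of the substrate left, 16.8% as target, and 29.9% gone through the sink.

The forecast named summer, with 5.4% for midnight, 3.6% for winter, 7.2% for summer and 4.1% for dawn: "heat kills catalyst faster than it speeds product formation". I parted from it there.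

The simulation gave midnight: 19.8% at midnight, 9.92% in winter, 15.8% in summer and 5.92% at dawn.

    free catalyst + target → spent catalyst (k = 0.227 /M/min, Ea = 58.0 kJ/mol)
    substrate + reagent ⇌ isomer of the product (K = 84.3 /M, k = 0.0755 /M/min, Ea = 56.0 kJ/mol, ΔH = 4.00 kJ/mol)
    free catalyst ⇌ dormant form (K = 0.508, k = 0.0248 /min, Ea = 107 kJ/mol, ΔH = −63.0 kJ/mol)
    substrate + reagent ⇌ target (K = 2.68 /M, k = 0.121 /M/min, Ea = 69.0 kJ/mol, ΔH = −46.0 kJ/mol)
    target + free catalyst ⇌ isomer of the product + free catalyst, rate k5*[free catalyst]*[target] forward; the back reaction follows from the equilibrium constant (k = 10.8 /M/min, Ea = 59.0 kJ/mol)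
    (constants at 60 °C)

One sink was the catalysed turning of target into isomer of the product. In winter, with that step taken away, target ended at 32.7% in place of 9.92%, whereas taking away the turning into spent catalyst, a part of the story, gave 7.60%. For a neighbour like midnight kept at 20 °C, the same ceiling of 30.8% with its slope and fractions left gave 8.63%, and that flask held 8.75%.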